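**Plan**
- Retrosynthesis: the allylic alcohol is traced back to a methyl propenoate and O1'–C2' is cut (cationic closure of a benzylic alcohol onto the ring C phenol). Then C2'–C5 and C3'–C3a' are cut together, giving rings A/B bromide 12, three-carbon alkenyl boronate 21 (C2', C3', C9') and ring C triflate 16. In 12, C2–C3 (carbene C–H insertion) and O1–CH2 (ether formation) are cut.
- The double cut is possible because C2' and C3' are adjacent sp3 carbons that each carry one aryl group (C5 of ring B on C2', C3a' of ring C on C3'), with oxygen on C2' and the hydroxymethyl carbon C9' on C3'. That is what an aryl nucleophile and an aryl electrophile leave after adding across a B–CH=CH–CH2O unit and exchange of boron for oxygen.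
- Forward: the dihydrofuran on ring B closes first (step 7), the three pieces are joined without ring formation (step 16), the dihydrofuran on ring C closes (step 18), and the ester is reduced last (step 19).
- Stereochemistry: C2 from the chiral dirhodium carboxylate and C3 by base epimerisation to trans. C3' comes from the chiral palladium ligand (alkene face) and C2' from anti addition, kept on oxidation and settled trans to C3' in the cationic closure.

Key step: step 16

Numbering: ring A is the guaiacyl ring; the dihydrobenzofuran on ring B has O1, C2, C3, C3a–C7a and C9 (CH2O on C3); the one on ring C carries primes.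
Assumption: Rh2(S-PTTL)4 is taken to give the (2R) insertion product and the (Sp,Sp) ligand the (3'S) coupling product, as in the closest model reactions; if a trial shows the opposite sense, the mirror-image catalyst is used and nothing else changes.
Compound 19 is a commercial compound.

**Step 1**
Reactants: 1 vanillin
Product: 2 3-methoxy-4-(methoxymethoxy)benzaldehyde
Conditions: MOMCl, i-Pr2NEt, CH2Cl2, 0 °C to rt
Reagents that add atoms: chloromethyl methyl ether, COCCl
Why: Base-mediated O-alkylation of the phenoxide (acetal ether formation) masks the ring A phenol with a group that tolerates base, hydride, carbenoid and organolithium chemistry and is removed in step 18.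

**Step 2**
Reactants: 2 3-methoxy-4-(methoxymethoxy)benzaldehyde
Product: 3 [3-methoxy-4-(methoxymethoxy)phenyl]methanol
Conditions: NaBH4, MeOH, 0 °C
Reagents that add atoms: none
Why: Chemoselective borohydride reduction of the aryl aldehyde gives the benzylic alcohol needed for ether formation.

**Step 3**
Reactants: 4 2-allyl-6-methoxyphenol
Product: 5 2-allyl-4-bromo-6-methoxyphenol
Conditions: NBS (1.0 equiv), MeCN, −10 to 0 °C
Reagents that add atoms: N-bromosuccinimide, O=C1CCC(=O)N1Br
Why: Electrophilic aromatic bromination is directed para to the free hydroxyl group, the most activated open position, and in a polar solvent at low temperature it should outpace attack on the isolated allyl double bond.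

**Step 4**
Reactants: 5 2-allyl-4-bromo-6-methoxyphenol; 3 [3-methoxy-4-(methoxymethoxy)phenyl]methanol
Product: 6 1-allyl-5-bromo-3-methoxy-2-{[3-methoxy-4-(methoxymethoxy)benzyl]oxy}benzene
Conditions: PPh3, DIAD, THF, 0 °C to rt
Reagents that add atoms: none
Why: Mitsunobu etherification joins the acidic phenol to the primary benzylic alcohol under neutral conditions, so no labile p-alkoxybenzyl halide has to be made.

**Step 5**
Reactants: 6 1-allyl-5-bromo-3-methoxy-2-{[3-methoxy-4-(methoxymethoxy)benzyl]oxy}benzene
Product: 7 methyl 2-(5-bromo-3-methoxy-2-{[3-methoxy-4-(methoxymethoxy)benzyl]oxy}phenyl)acetate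
Conditions: O3, NaOH (2.5 M in MeOH), CH2Cl2, −78 °C
Reagents that add atoms: ozone, [O-][O+]=O; methanol, CO
Why: Ozonolysis in methanolic NaOH (Marshall protocol) converts the terminal alkene directly into the methyl ester, the aldehyde methyl hemiacetal being oxidised by ozone and the terminal carbon leaving as formate; the electron-rich arenes react far more slowly than the alkene if ozone is dosed to the end point.

**Step 6**
Reactants: 7 methyl 2-(5-bromo-3-methoxy-2-{[3-methoxy-4-(methoxymethoxy)benzyl]oxy}phenyl)acetate
Product: 8 methyl 2-diazo-2-(5-bromo-3-methoxy-2-{[3-methoxy-4-(methoxymethoxy)benzyl]oxy}phenyl)acetate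
Conditions: 4-acetamidobenzenesulfonyl azide, DBU, MeCN, 0 °C to rt
Reagents that add atoms: 4-acetamidobenzenesulfonyl azide, CC(=O)Nc1ccc(cc1)S(=O)(=O)N=[N+]=[N-]
Why: Regitz diazo transfer to the benzylic ester enolate gives the donor/acceptor aryldiazoacetate.

**Step 7**
Reactants: 8 methyl 2-diazo-2-(5-bromo-3-methoxy-2-{[3-methoxy-4-(methoxymethoxy)benzyl]oxy}phenyl)acetate
Product: 9 methyl (2R,3S)-5-bromo-7-methoxy-2-[3-methoxy-4-(methoxymethoxy)phenyl]-2,3-dihydro-1-benzofuran-3-carboxylate (cis)
Conditions: Rh2(S-PTTL)4 (dirhodium tetrakis[N-phthaloyl-(S)-tert-leucinate], 1 mol%), toluene, −78 to −40 °C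
Reagents that add atoms: none
Why: The dirhodium carboxylate turns the diazo ester into a donor/acceptor carbenoid that inserts into one of the two enantiotopic benzylic C–H bonds of the ether (intramolecular 1,5 C–H insertion, closing the five-membered ring at C2–C3), the phthalimido wall of the catalyst selecting the hydrogen that leads to (2R) and the concerted transition state giving the cis ester, as known for 2-benzyloxyphenyl diazoacetates including 5-bromo examples.

**Step 8**
Reactants: 9 cis ester (2R,3S)
Product: 10 methyl (2R,3R)-5-bromo-7-methoxy-2-[3-methoxy-4-(methoxymethoxy)phenyl]-2,3-dihydro-1-benzofuran-3-carboxylate (trans)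
Conditions: NaOMe (0.3 equiv), MeOH, rt
Reagents that add atoms: none
Why: Reversible enolisation at C3 (base-mediated epimerisation) moves the ester to the thermodynamically preferred side, trans to the aryl group, while C2 is untouched, so (2R,3R) results.

**Step 9**
Reactants: 10 trans ester (2R,3R)
Product: 11 {(2R,3S)-5-bromo-7-methoxy-2-[3-methoxy-4-(methoxymethoxy)phenyl]-2,3-dihydro-1-benzofuran-3-yl}methanol
Conditions: i-Bu2AlH (2.5 equiv), CH2Cl2, −78 to 0 °C; aq. potassium sodium tartrate
Reagents that add atoms: none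
Why: Hydride reduction of the ester to the primary alcohol leaves both stereocentres and, at low temperature, the aryl bromide unchanged (the C3 descriptor becomes S only because the priorities change).

**Step 10**
Reactants: 11 primary alcohol (2R,3S)
Product: 12 tert-butyl({(2R,3S)-5-bromo-7-methoxy-2-[3-methoxy-4-(methoxymethoxy)phenyl]-2,3-dihydro-1-benzofuran-3-yl}methoxy)dimethylsilane
Conditions: TBSCl, imidazole, DMF, rt
Reagents that add atoms: tert-butyldimethylsilyl chloride, CC(C)(C)[Si](C)(C)Cl
Why: Silylation of the primary alcohol removes the only acidic proton before the bromine–lithium exchange.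

**Step 11**
Reactants: 13 3,4-dihydroxy-5-methoxybenzaldehyde
Product: 14 3-hydroxy-5-methoxy-4-(methoxymethoxy)benzaldehyde
Conditions: MOMCl (1.05 equiv), K2CO3 (1.1 equiv), acetone, 0 °C to rt
Reagents that add atoms: chloromethyl methyl ether, COCCl
Why: The hydroxyl group para to the formyl group is the more acidic one, so one equivalent of carbonate forms its phenoxide and the alkylation (Williamson type) is regioselective for O4.

**Step 12**
Reactants: 14 3-hydroxy-5-methoxy-4-(methoxymethoxy)benzaldehyde
Product: 15 methyl (E)-3-[3-hydroxy-5-methoxy-4-(methoxymethoxy)phenyl]prop-2-enoate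
Conditions: Ph3P=CHCO2Me, toluene, 60 °C
Reagents that add atoms: methyl (triphenylphosphoranylidene)acetate, COC(=O)C=P(c1ccccc1)(c1ccccc1)c1ccccc1
Why: Wittig olefination with the stabilised ylide gives the (E)-propenoate and tolerates the free phenol.

**Step 13**
Reactants: 15 methyl (E)-3-[3-hydroxy-5-methoxy-4-(methoxymethoxy)phenyl]prop-2-enoate
Product: 16 methyl (E)-3-[3-methoxy-4-(methoxymethoxy)-5-(trifluoromethylsulfonyloxy)phenyl]prop-2-enoate
Conditions: Tf2O, pyridine, CH2Cl2, −20 to 0 °C
Reagents that add atoms: trifluoromethanesulfonic anhydride, O=S(=O)(OS(=O)(=O)C(F)(F)F)C(F)(F)F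
Why: O-Sulfonylation of the remaining phenol turns it into the aryl electrophile, pyridine keeping the medium basic so that the acetal survives.

**Step 14**
Reactants: 17 acenaphthoquinone
Product: 18 cis-1,2-dimethyl-1,2-dihydroacenaphthylene-1,2-diol (meso)
Conditions: AlMe3 (3 equiv), toluene, 0 °C to rt; aq. potassium sodium tartrate; recrystallisation
Reagents that add atoms: trimethylaluminium, C[Al](C)C
Why: Twofold carbonyl addition of AlMe3 gives the tertiary diol, the second methyl group being delivered to the aluminium-chelated α-alkoxy ketone anti to the O–Al bond, so the cis diol, the only one that can span boron, should predominate and is purified by crystallisation.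

**Step 15**
Reactants: 19 tert-butyldimethyl(prop-2-yn-1-yloxy)silane; 18 cis-1,2-dimethyl-1,2-dihydroacenaphthylene-1,2-diol
Product: 21 (E)-3-(tert-butyldimethylsilyloxy)prop-1-enyl boronate of diol 18, via alkenyl catecholboronate 20 (not isolated)
Conditions: catecholborane (1.1 equiv), Cy2BH (5 mol%), THF, rt; then 18, rt
Reagents that add atoms: catecholborane, B1Oc2ccccc2O1
Why: Syn hydroboration of the terminal alkyne places boron on the terminal carbon and gives the (E)-alkenyl boronate, whose labile catechol ester is exchanged for the hindered cis-diol by transesterification.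

**Step 16**
Reactants: 12 rings A/B bromide; 21 (E)-alkenyl boronate of diol 18; 16 ring C aryl triflate
Product: 24 (2'R,3'S)-1,2-diaryl-3-silyloxypropyl boronate of diol 18 joining rings B and C, via ring B aryllithium 22 (not isolated), via lithium boron ate complex 23 (not isolated)
Conditions: 12, t-BuLi (2.0 equiv), Et2O, −78 °C; 21, −78 °C to rt; solvent change to THF; KOSO2CF3 (2 equiv), Pd(OAc)2 (3 mol%), (αR,αR,Sp,Sp)-1,1'-bis[bis(3,5-dimethylphenyl)phosphino]-2,2'-bis[(dimethylamino)(phenyl)methyl]ferrocene (3.6 mol%), 16 (1.1 equiv), THF, 60 °C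
Reagents that add atoms: none
Why: Bromine–lithium exchange gives aryllithium 22, which adds to the boron of 21 to form the four-coordinate ate complex 23; zerovalent palladium inserts into the C–O bond of triflate 16, the resulting cationic arylpalladium species (divalent palladium) binds the electron-rich alkene of 23 and triggers a 1,2-metallate shift of the ring B aryl group from boron to C2' anti to the metal, and reductive elimination from the C3'–palladium bond with retention forms C3'–C3a'. The closest known reaction type is the palladium-catalysed enantio- and diastereoselective conjunctive cross-coupling of β-substituted alkenyl boron ate complexes of this hindered diol with aryl triflates. No ring is closed. C3' is set by the ferrocenyl bisphosphine, which chooses the alkene face that palladium occupies, and C2' follows from the anti addition across the (E)-alkene, which should give the (2'R,3'S) boronate. The step needs migration to outrun direct Suzuki-type transmetallation and β-hydride elimination, which the hindered, poorly transferring diol ester and the wide-bite-angle ligand secure, and it needs a halide-free cycle, which KOSO2CF3 provides by precipitating bromide. The ester, acetal and silyl ether groups should be inert because no free organolithium remains once 23 has formed.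

**Step 17**
Reactants: 24 (2'R,3'S) boronate
Product: 25 (2'R,3'S)-benzylic alcohol: methyl (E)-3-{3-[1-(tert-butyldimethylsilyloxy)-3-hydroxy-3-(rings A/B aryl)propan-2-yl]-5-methoxy-4-(methoxymethoxy)phenyl}prop-2-enoate
Conditions: NaBO3·4H2O (5 equiv), THF/H2O 1:1, rt
Reagents that add atoms: sodium perborate, [Na+].[O-]OB=O
Why: Perborate oxidation of the C–B bond (1,2-shift of carbon from boron to oxygen) occurs with retention at C2' and is mild enough to spare the propenoate, so the (2'R,3'S) alcohol results.

**Step 18**
Reactants: 25 (2'R,3'S)-benzylic alcohol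
Product: 27 methyl (E)-3-{(2R,3S)-2-[(2R,3S)-2-(4-hydroxy-3-methoxyphenyl)-3-(hydroxymethyl)-7-methoxy-2,3-dihydro-1-benzofuran-5-yl]-3-(hydroxymethyl)-7-methoxy-2,3-dihydro-1-benzofuran-5-yl}prop-2-enoate, via open-chain pentaol 26 (not isolated)
Conditions: HCl (1.25 M in MeOH)/THF 1:1, 0 to 40 °C
Reagents that add atoms: none
Why: Acidic methanol cleaves both aryl acetals and both silyl ethers, and the p-alkoxybenzylic alcohol at C2' ionises to a cation stabilised by O1 of ring B that is captured by the freed ring C phenol (SN1 etherification closing the five-membered ring), the new C2' centre settling trans to the C3' hydroxymethyl group for steric reasons, that is with net retention as (2'R), while any reversible opening at C2 re-closes trans in the same way.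

**Step 19**
Reactants: 27 cyclised methyl propenoate
Product: 28 (E)-3-{(2R,3S)-2-[(2R,3S)-2-(4-hydroxy-3-methoxyphenyl)-3-(hydroxymethyl)-7-methoxy-2,3-dihydro-1-benzofuran-5-yl]-3-(hydroxymethyl)-7-methoxy-2,3-dihydro-1-benzofuran-5-yl}prop-2-en-1-ol (CNP0250921.1)
Conditions: i-Bu2AlH (8 equiv), THF/CH2Cl2, −78 to 0 °C; aq. potassium sodium tartrate
Reagents that add atoms: none
Why: Diisobutylaluminium hydride, after deprotonating the three hydroxyl groups, reduces the conjugated ester by 1,2-addition to the (E)-allylic alcohol, as established for phenolic dihydrobenzofuran ferulate dimers, and no stereocentre is involved.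

**Compound list**
1 | vanillin | COc1cc(C=O)ccc1O | starting material
2 | 3-methoxy-4-(methoxymethoxy)benzaldehyde | COCOc1ccc(C=O)cc1OC | intermediate
3 | [3-methoxy-4-(methoxymethoxy)phenyl]methanol | COCOc1ccc(CO)cc1OC | intermediate
4 | 2-allyl-6-methoxyphenol | C=CCc1cccc(OC)c1O | starting material
5 | 2-allyl-4-bromo-6-methoxyphenol | C=CCc1cc(Br)cc(OC)c1O | intermediate
6 | 1-allyl-5-bromo-3-methoxy-2-{[3-methoxy-4-(methoxymethoxy)benzyl]oxy}benzene | C=CCc1cc(Br)cc(OC)c1OCc1ccc(OCOC)c(OC)c1 | intermediate
7 | methyl 2-(5-bromo-3-methoxy-2-{[3-methoxy-4-(methoxymethoxy)benzyl]oxy}phenyl)acetate | COC(=O)Cc1cc(Br)cc(OC)c1OCc1ccc(OCOC)c(OC)c1 | intermediate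
8 | methyl 2-diazo-2-(5-bromo-3-methoxy-2-{[3-methoxy-4-(methoxymethoxy)benzyl]oxy}phenyl)acetate | COC(=O)C(=[N+]=[N-])c1cc(Br)cc(OC)c1OCc1ccc(OCOC)c(OC)c1 | intermediate
9 | methyl (2R,3S)-5-bromo-7-methoxy-2-[3-methoxy-4-(methoxymethoxy)phenyl]-2,3-dihydro-1-benzofuran-3-carboxylate (cis) | COc1cc([C@@H]2Oc3c(OC)cc(Br)cc3[C@@H]2C(=O)OC)ccc1OCOC | intermediate
10 | methyl (2R,3R)-5-bromo-7-methoxy-2-[3-methoxy-4-(methoxymethoxy)phenyl]-2,3-dihydro-1-benzofuran-3-carboxylate (trans) | COc1cc([C@@H]2Oc3c(OC)cc(Br)cc3[C@H]2C(=O)OC)ccc1OCOC | intermediate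
11 | {(2R,3S)-5-bromo-7-methoxy-2-[3-methoxy-4-(methoxymethoxy)phenyl]-2,3-dihydro-1-benzofuran-3-yl}methanol | COc1cc([C@@H]2Oc3c(OC)cc(Br)cc3[C@H]2CO)ccc1OCOC | intermediate
12 | rings A/B bromide: tert-butyldimethylsilyl ether of 11 | COc1cc([C@@H]2Oc3c(OC)cc(Br)cc3[C@H]2CO[Si](C)(C)C(C)(C)C)ccc1OCOC | intermediate
13 | 3,4-dihydroxy-5-methoxybenzaldehyde | COc1cc(C=O)cc(O)c1O | starting material
14 | 3-hydroxy-5-methoxy-4-(methoxymethoxy)benzaldehyde | COCOc1c(O)cc(C=O)cc1OC | intermediate
15 | methyl (E)-3-[3-hydroxy-5-methoxy-4-(methoxymethoxy)phenyl]prop-2-enoate | COCOc1c(O)cc(/C=C/C(=O)OC)cc1OC | intermediate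
16 | ring C triflate: methyl (E)-3-[3-methoxy-4-(methoxymethoxy)-5-(trifluoromethylsulfonyloxy)phenyl]prop-2-enoate | COCOc1c(OC)cc(/C=C/C(=O)OC)cc1OS(=O)(=O)C(F)(F)F | intermediate
17 | acenaphthoquinone | O=C1C(=O)c2cccc3cccc1c23 | starting material
18 | cis-1,2-dimethyl-1,2-dihydroacenaphthylene-1,2-diol | C[C@]1(O)c2cccc3cccc(c23)[C@@]1(C)O | intermediate
19 | tert-butyldimethyl(prop-2-yn-1-yloxy)silane | C#CCO[Si](C)(C)C(C)(C)C | starting material
20 | 2-[(E)-3-(tert-butyldimethylsilyloxy)prop-1-enyl]-1,3,2-benzodioxaborole | CC(C)(C)[Si](C)(C)OC/C=C/B1Oc2ccccc2O1 | intermediate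
21 | (E)-3-(tert-butyldimethylsilyloxy)prop-1-enyl boronate of diol 18 | CC(C)(C)[Si](C)(C)OC/C=C/B1O[C@@]2(C)c3cccc4cccc(c34)[C@@]2(C)O1 | intermediate
22 | ring B C5 aryllithium from 12 | COc1cc([C@@H]2Oc3c(OC)cc([Li])cc3[C@H]2CO[Si](C)(C)C(C)(C)C)ccc1OCOC | intermediate
23 | lithium aryl(alkenyl)borate of diol 18 (boron configuration not defined) | [Li+].COc1cc([C@@H]2Oc3c(OC)cc([B-]4(/C=C/CO[Si](C)(C)C(C)(C)C)O[C@@]5(C)c6cccc7cccc(c67)[C@@]5(C)O4)cc3[C@H]2CO[Si](C)(C)C(C)(C)C)ccc1OCOC | intermediate
24 | (2'R,3'S)-1,2-diaryl-3-silyloxypropyl boronate of diol 18 | COc1cc([C@@H]2Oc3c(OC)cc([C@H](B4O[C@@]5(C)c6cccc7cccc(c67)[C@@]5(C)O4)[C@H](CO[Si](C)(C)C(C)(C)C)c4cc(/C=C/C(=O)OC)cc(OC)c4OCOC)cc3[C@H]2CO[Si](C)(C)C(C)(C)C)ccc1OCOC | intermediate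
25 | (2'R,3'S)-benzylic alcohol from 24 | COc1cc([C@@H]2Oc3c(OC)cc([C@H](O)[C@H](CO[Si](C)(C)C(C)(C)C)c4cc(/C=C/C(=O)OC)cc(OC)c4OCOC)cc3[C@H]2CO[Si](C)(C)C(C)(C)C)ccc1OCOC | intermediate
26 | open-chain pentaol (both phenols, C2'–OH, C9–OH and C9'–OH free) | COc1cc([C@@H]2Oc3c(OC)cc([C@H](O)[C@H](CO)c4cc(/C=C/C(=O)OC)cc(OC)c4O)cc3[C@H]2CO)ccc1O | intermediate
27 | methyl (E)-propenoate of the target skeleton (2R,3S,2'R,3'S) | COc1cc([C@@H]2Oc3c(OC)cc([C@@H]4Oc5c(OC)cc(/C=C/C(=O)OC)cc5[C@H]4CO)cc3[C@H]2CO)ccc1O | intermediate
28 | CNP0250921.1, (2R,3S,2'R,3'S) | COc1cc([C@@H]2Oc3c(OC)cc([C@@H]4Oc5c(OC)cc(/C=C/CO)cc5[C@H]4CO)cc3[C@H]2CO)ccc1O | target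

**Step count**
Total step count: 19. Longest linear sequence: 13 (steps 1, 2, 4–10, 16–19).

**Steps most likely to fail**

Step 16. The hindered boronate may capture the functionalised aryllithium slowly, so that proton abstraction and bromide carried into the palladium cycle stall turnover and give reduced arene. The fallback sets out from 12 and 19 and returns at 23, with the boron and carbanion partners changing places. Aryllithium 22 would be quenched with B(OMe)3 and hydrolysed to the ring B boronic acid F1, which condenses with diol 18 (MgSO4, CH2Cl2) to the ring B aryl boronate of diol 18 F2. Alkyne 19 would be hydrostannylated (Bu3SnH, AIBN, 80 °C) to the (E)-alkenylstannane F3, and tin–lithium exchange with n-BuLi (THF, −78 °C) gives the halide-free (E)-alkenyllithium F4. Addition of F4 to F2 gives the same ate complex 23, which is coupled with 16 under the palladium conditions of step 16 without a halide scavenger.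

Step 7. The 7-methoxy group beside the ether oxygen may change how the benzyloxy group sits in the chiral pocket, so that enantiofacial discrimination in the insertion is lost. The fallback sets out from 8 and returns at 11, replacing asymmetric catalysis by resolution. Rh2(OAc)4 in CH2Cl2 would give the racemic cis ester F5, NaOMe in MeOH the racemic trans ester F6, and i-Bu2AlH the racemic trans alcohol F7. F7 is resolved by preparative chromatography on a cellulose tris(3,5-dimethylphenylcarbamate) phase, the (2R,3S) enantiomer being 11.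

Step 18. With several groups leaving at different rates, methanol may trap the C2' cation, and the free C9' hydroxymethyl group may fragment with loss of formaldehyde before the ring closes. The fallback sets out from 25 and returns at 27, separating unmasking from closure. The aryl acetals would be removed first without protic acid (TMSOTf, 2,2'-bipyridyl, CH2Cl2, 0 °C; then H2O) to give the open-chain diphenol bis-silyl ether F8. Catalytic BF3·OEt2 in CH2Cl2 at −40 °C then closes O1'–C2' with no competing nucleophile and with C9' still silylated, giving the cyclised bis-silyl ether F9. Bu4NF buffered with AcOH in THF removes both silyl groups to give 27.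

**Further compounds**
F1 | step 16 | ring B boronic acid from 12 | COc1cc([C@@H]2Oc3c(OC)cc(B(O)O)cc3[C@H]2CO[Si](C)(C)C(C)(C)C)ccc1OCOC
F2 | step 16 | ring B aryl boronate of diol 18 | COc1cc([C@@H]2Oc3c(OC)cc(B4O[C@@]5(C)c6cccc7cccc(c67)[C@@]5(C)O4)cc3[C@H]2CO[Si](C)(C)C(C)(C)C)ccc1OCOC
F3 | step 16 | (E)-tributyl[3-(tert-butyldimethylsilyloxy)prop-1-enyl]stannane | CCCC[Sn](CCCC)(CCCC)/C=C/CO[Si](C)(C)C(C)(C)C
F4 | step 16 | (E)-3-(tert-butyldimethylsilyloxy)prop-1-enyllithium | [Li]/C=C/CO[Si](C)(C)C(C)(C)C
F5 | step 7 | racemic cis ester (9 and its enantiomer) | COc1cc([C@@H]2Oc3c(OC)cc(Br)cc3[C@@H]2C(=O)OC)ccc1OCOC.COc1cc([C@H]2Oc3c(OC)cc(Br)cc3[C@H]2C(=O)OC)ccc1OCOC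
F6 | step 7 | racemic trans ester (10 and its enantiomer) | COc1cc([C@@H]2Oc3c(OC)cc(Br)cc3[C@H]2C(=O)OC)ccc1OCOC.COc1cc([C@H]2Oc3c(OC)cc(Br)cc3[C@@H]2C(=O)OC)ccc1OCOC
F7 | step 7 | racemic trans alcohol (11 and its enantiomer) | COc1cc([C@@H]2Oc3c(OC)cc(Br)cc3[C@H]2CO)ccc1OCOC.COc1cc([C@H]2Oc3c(OC)cc(Br)cc3[C@@H]2CO)ccc1OCOC
F8 | step 18 | open-chain diphenol bis-silyl ether | COc1cc([C@@H]2Oc3c(OC)cc([C@H](O)[C@H](CO[Si](C)(C)C(C)(C)C)c4cc(/C=C/C(=O)OC)cc(OC)c4O)cc3[C@H]2CO[Si](C)(C)C(C)(C)C)ccc1O
F9 | step 18 | cyclised bis-silyl ether of 27 | COc1cc([C@@H]2Oc3c(OC)cc([C@@H]4Oc5c(OC)cc(/C=C/C(=O)OC)cc5[C@H]4CO[Si](C)(C)C(C)(C)C)cc3[C@H]2CO[Si](C)(C)C(C)(C)C)ccc1O
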